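The carotenoid is cut at C11=C12 and C11'=C12' into two C15 phosphonium salts and the C10 trienedial; both end groups come from one actinol-derived alcohol 8. The strategy rests on the C6=C7 bond of the 2,5-dihydrofuran ring (O, C5, C6, C7, C8): this lone ring alkene lies between ring-fusion carbon C6 and C7, which is flanked by the ether stereocentre C8. Its precursor is therefore the open bis-allylic ether 17, C5–O–C8 intact, with a methylidene on C6 and a vinyl group on C8 (C8 set by iridium-catalysed etherification). Ring-closing olefin metathesis closes the five-membered ring in one operation, forming the trisubstituted alkene without touching C5 or C8.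

Key step: step 12

Remark on numbering: carotenoid locants are used for atoms; unprimed locants belong to the dihydrofuran half, primed locants to the triol half.
Remark on step 11: the (Sa,Sc,Sc) phosphoramidite is assumed to give the (S)-configured C8–O centre, as with aryl- and alkenyl-substituted allyl carbonates and oxygen nucleophiles; if the sense were opposite, its mirror image would be used.
Remark on supply: compounds 1, 9, 22 and 27 are taken as purchased.

Step 1
Reactants: 1 (4R,6R)-4-hydroxy-2,2,6-trimethylcyclohexan-1-one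
Product: 2 (4R,6R)-4-{[tert-butyl(dimethyl)silyl]oxy}-2,2,6-trimethylcyclohexan-1-one
Conditions: TBSCl, imidazole, DMF, rt
Reagents that add atoms: tert-butyl(chloro)dimethylsilane, CC(C)(C)[Si](C)(C)Cl
Why: Imidazole-promoted silylation of the only hydroxyl group protects it for the organolithium and hydride steps; no stereocentre is affected.

Step 2
Reactants: 2 (4R,6R)-4-{[tert-butyl(dimethyl)silyl]oxy}-2,2,6-trimethylcyclohexan-1-one
Product: 3 N'-[(1E,4R,6R)-4-{[tert-butyl(dimethyl)silyl]oxy}-2,2,6-trimethylcyclohexylidene]-2,4,6-tri(propan-2-yl)benzenesulfonohydrazide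
Conditions: 2,4,6-triisopropylbenzenesulfonohydrazide, cat. PPTS, THF, 4 Å MS, rt
Reagents that add atoms: 2,4,6-tri(propan-2-yl)benzenesulfonohydrazide, CC(C)c1cc(C(C)C)c(S(=O)(=O)NN)c(C(C)C)c1
Why: Acid-catalysed condensation of the hindered ketone should give the hydrazone with its N–N bond turned away from the quaternary carbon, the geometry the Shapiro reaction needs.

Step 3
Reactants: 3 N'-[(1E,4R,6R)-4-{[tert-butyl(dimethyl)silyl]oxy}-2,2,6-trimethylcyclohexylidene]-2,4,6-tri(propan-2-yl)benzenesulfonohydrazide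
Product: 5 [(4R)-4-{[tert-butyl(dimethyl)silyl]oxy}-2,6,6-trimethylcyclohex-1-en-1-yl]methanol, via vinyllithium 4 (not isolated)
Conditions: n-BuLi (2.3 equiv), TMEDA, hexane/THF, −78 → 0 °C; then dry paraformaldehyde, −78 °C → rt
Reagents that add atoms: formaldehyde (from paraformaldehyde), C=O
Why: Shapiro reaction: deprotonation at N–H and at the only α-C–H, then loss of sulfinate and N2, should give the tetrasubstituted vinyllithium, which adds to formaldehyde; the former α-stereocentre becomes sp2 as intended and the silyloxy carbon is untouched.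

Step 4
Reactants: 5 [(4R)-4-{[tert-butyl(dimethyl)silyl]oxy}-2,6,6-trimethylcyclohex-1-en-1-yl]methanol
Product: 6 [(1R,4S,6R)-4-{[tert-butyl(dimethyl)silyl]oxy}-2,2,6-trimethyl-7-oxabicyclo[4.1.0]heptan-1-yl]methanol (epoxide oxygen trans to the silyloxy group)
Conditions: Ti(OiPr)4, D-(−)-diethyl tartrate, t-BuOOH, 4 Å MS, CH2Cl2, −20 °C
Reagents that add atoms: tert-butyl hydroperoxide, CC(C)(C)OO
Why: Sharpless asymmetric epoxidation, in which the D-(−)-tartrate–titanium complex delivers oxygen to the alkene face opposite to the silyloxy group (reagent control), sets C5 (R) and the second epoxide carbon C6 in one event.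

Step 5
Reactants: 6 [(1R,4S,6R)-4-{[tert-butyl(dimethyl)silyl]oxy}-2,2,6-trimethyl-7-oxabicyclo[4.1.0]heptan-1-yl]methanol
Product: 7 tert-butyl{[(1R,3S,6S)-6-(iodomethyl)-1,5,5-trimethyl-7-oxabicyclo[4.1.0]heptan-3-yl]oxy}dimethylsilane
Conditions: PPh3, I2, imidazole, toluene/MeCN, rt → 50 °C
Reagents that add atoms: iodine, II
Why: Appel-type iodination (phosphine, iodine, imidazole) replaces the primary hydroxyl by iodide at the oxiranylmethyl carbon without opening the epoxide.

Step 6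
Reactants: 7 tert-butyl{[(1R,3S,6S)-6-(iodomethyl)-1,5,5-trimethyl-7-oxabicyclo[4.1.0]heptan-3-yl]oxy}dimethylsilane
Product: 8 (1R,5S)-5-{[tert-butyl(dimethyl)silyl]oxy}-1,3,3-trimethyl-2-methylidenecyclohexan-1-ol
Conditions: activated Zn dust, AcOH (1.5 equiv), EtOH, 40 °C
Reagents that add atoms: none
Why: Reductive opening of a 2,3-epoxy iodide: zinc inserts into the C–I bond and β-elimination cleaves the C6–O epoxide bond, which unveils the C6 methylidene and the tertiary C5 alcohol with the C5–O bond, and hence the C5 configuration, untouched.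

Step 7
Reactants: 9 (2E)-3-methylpent-2-en-4-yn-1-ol
Product: 10 triethyl{[(2E)-3-methylpent-2-en-4-yn-1-yl]oxy}silane
Conditions: Et3SiCl, imidazole, CH2Cl2, 0 °C
Reagents that add atoms: chlorotriethylsilane, CC[Si](Cl)(CC)CC
Why: Standard silylation gives a primary silyl ether that can later be removed in the presence of the secondary tert-butyldimethylsilyl ether.

Step 8
Reactants: 10 triethyl{[(2E)-3-methylpent-2-en-4-yn-1-yl]oxy}silane
Product: 12 (4E)-4-methyl-6-[(triethylsilyl)oxy]hex-4-en-2-yn-1-ol, via lithium acetylide 11 (not isolated)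
Conditions: n-BuLi, THF, −78 °C; then dry paraformaldehyde, −78 °C → rt
Reagents that add atoms: formaldehyde (from paraformaldehyde), C=O
Why: The lithium acetylide adds to formaldehyde (1,2-addition) and so brings in the carbon that later leaves as ethene.

Step 9
Reactants: 12 (4E)-4-methyl-6-[(triethylsilyl)oxy]hex-4-en-2-yn-1-ol
Product: 13 (2E,4E)-4-methyl-6-[(triethylsilyl)oxy]hexa-2,4-dien-1-ol
Conditions: NaAlH2(OCH2CH2OMe)2 (Red-Al), THF, 0 °C; aqueous potassium sodium tartrate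
Reagents that add atoms: none
Why: Alkoxide-directed trans-hydroalumination of the propargylic alcohol followed by protonolysis should give the E-allylic alcohol and leave the trisubstituted alkene and the silyl ether alone.

Step 10
Reactants: 13 (2E,4E)-4-methyl-6-[(triethylsilyl)oxy]hexa-2,4-dien-1-ol
Product: 14 methyl (2E,4E)-4-methyl-6-[(triethylsilyl)oxy]hexa-2,4-dien-1-yl carbonate
Conditions: ClCO2Me, pyridine, CH2Cl2, 0 °C
Reagents that add atoms: methyl chloroformate, COC(=O)Cl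
Why: Acylation of the primary allylic alcohol installs the carbonate leaving group needed for ionisation by iridium.

Step 11
Reactants: 8 (1R,5S)-5-{[tert-butyl(dimethyl)silyl]oxy}-1,3,3-trimethyl-2-methylidenecyclohexan-1-ol; 14 methyl (2E,4E)-4-methyl-6-[(triethylsilyl)oxy]hexa-2,4-dien-1-yl carbonate
Product: 17 tert-butyl(dimethyl){[(1S,3R)-3,5,5-trimethyl-4-methylidene-3-({(3S,4E)-4-methyl-6-[(triethylsilyl)oxy]hexa-1,4-dien-3-yl}oxy)cyclohexyl]oxy}silane, via lithium alkoxide 15 (not isolated), via copper alkoxide 16 (not isolated)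
Conditions: 8, n-BuLi (1.0 equiv), THF, −78 → 0 °C; CuI (1.0 equiv); then 14, [Ir(cod)Cl]2 (2 mol%), (Sa,Sc,Sc)-O,O'-(1,1'-binaphthalene-2,2'-diyl)-N,N-bis(1-phenylethyl)phosphoramidite (4 mol%, pre-activated with n-PrNH2), THF, rt
Reagents that add atoms: none
Why: Iridium-catalysed asymmetric allylic etherification: ionisation of the carbonate gives an allyl-iridium complex that the copper alkoxide should attack at the substituted terminus, so that the branched ether forms and the new C8 stereocentre is set (S) by the chiral phosphoramidite (catalyst control over the chiral alkoxide), while C5 is a spectator.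

Step 12
Reactants: 17 tert-butyl(dimethyl){[(1S,3R)-3,5,5-trimethyl-4-methylidene-3-({(3S,4E)-4-methyl-6-[(triethylsilyl)oxy]hexa-1,4-dien-3-yl}oxy)cyclohexyl]oxy}silane
Product: 18 tert-butyl(dimethyl){[(2S,6S,7aR)-4,4,7a-trimethyl-2-{(2E)-4-[(triethylsilyl)oxy]but-2-en-2-yl}-2,4,5,6,7,7a-hexahydro-1-benzofuran-6-yl]oxy}silane
Conditions: second-generation Grubbs catalyst (H2IMes)(PCy3)Cl2Ru=CHPh (10 mol%), 1,4-benzoquinone (20 mol%), degassed toluene (0.005 M), 80 °C, Ar sparge
Reagents that add atoms: none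
Why: Olefin metathesis: the ruthenium benzylidene exchanges onto the unhindered C8 vinyl group to give a C7 alkylidene, which adds across the C6 methylidene ([2+2]) and cycloreverts with loss of ethene, so that C7 and C6 end up doubly bonded. The closest known reaction type is ring-closing metathesis of bis-allylic ethers to 2,5-dihydrofurans that carry a trisubstituted ring alkene. One ring closes, the five-membered dihydrofuran (O, C5, C6, C7, C8), by joining two exocyclic alkene carbons through a metallacyclobutane; the cyclohexane ring is already present. No stereocentre is created: C5 (from step 4) and C8 (from step 11) take no part in the bond changes and are carried through unchanged. The step needs site selectivity among three alkenes and suppression of double-bond migration towards the ring oxygen: only the vinyl/methylidene pair can give an unstrained ring (closure onto C9=C10 would give a three- or four-membered ring), high dilution disfavours dimerisation and benzoquinone intercepts ruthenium hydrides. Loss of ethene makes the closure irreversible despite the neopentyl surroundings of C6.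

Step 13
Reactants: 18 tert-butyl(dimethyl){[(2S,6S,7aR)-4,4,7a-trimethyl-2-{(2E)-4-[(triethylsilyl)oxy]but-2-en-2-yl}-2,4,5,6,7,7a-hexahydro-1-benzofuran-6-yl]oxy}silane
Product: 19 (2E)-3-[(2S,6S,7aR)-6-{[tert-butyl(dimethyl)silyl]oxy}-4,4,7a-trimethyl-2,4,5,6,7,7a-hexahydro-1-benzofuran-2-yl]but-2-en-1-ol
Conditions: HF·pyridine, excess pyridine, THF, 0 °C
Reagents that add atoms: none
Why: Buffered fluoride should remove the unhindered primary allylic triethylsilyl ether far faster than the secondary tert-butyldimethylsilyl ether, and the near-neutral medium spares the acid-labile bis-allylic C8–O bond.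

Step 14
Reactants: 19 (2E)-3-[(2S,6S,7aR)-6-{[tert-butyl(dimethyl)silyl]oxy}-4,4,7a-trimethyl-2,4,5,6,7,7a-hexahydro-1-benzofuran-2-yl]but-2-en-1-ol
Product: 21 {(2E)-3-[(2S,6S,7aR)-6-{[tert-butyl(dimethyl)silyl]oxy}-4,4,7a-trimethyl-2,4,5,6,7,7a-hexahydro-1-benzofuran-2-yl]but-2-en-1-yl}(triphenyl)phosphonium bromide, via allylic bromide 20 (not isolated)
Conditions: NBS, Me2S, CH2Cl2, −20 → 0 °C; then PPh3, rt
Reagents that add atoms: N-bromosuccinimide, O=C1CCC(=O)N1Br; triphenylphosphine, c1ccc(P(c2ccccc2)c2ccccc2)cc1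
Why: Corey–Kim bromination, which is specific for allylic alcohols and runs without acid, followed by SN2 quaternisation of triphenylphosphine should give the Wittig salt with the C9=C10 geometry intact.

Step 15
Reactants: 21 {(2E)-3-[(2S,6S,7aR)-6-{[tert-butyl(dimethyl)silyl]oxy}-4,4,7a-trimethyl-2,4,5,6,7,7a-hexahydro-1-benzofuran-2-yl]but-2-en-1-yl}(triphenyl)phosphonium bromide; 22 (2E,4E,6E)-2,7-dimethylocta-2,4,6-trienedial
Product: 24 (2E,4E,6E,8E,10E)-11-[(2S,6S,7aR)-6-{[tert-butyl(dimethyl)silyl]oxy}-4,4,7a-trimethyl-2,4,5,6,7,7a-hexahydro-1-benzofuran-2-yl]-2,7-dimethyldodeca-2,4,6,8,10-pentaenal, via phosphorus ylide 23 (not isolated)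
Conditions: 22 (3 equiv), NaOMe (1.1 equiv), CH2Cl2/MeOH, −10 °C → rt; then n-heptane, 80 °C (Z → E at C11=C12), Ar, dark
Reagents that add atoms: none
Why: Wittig olefination of the semistabilised allylic ylide with an excess of the symmetrical dialdehyde should stop at the mono-olefin and form C11=C12, the hindered 11Z isomer being equilibrated thermally to E; the ylide is the formal oxa-Michael adduct of a dienylphosphonium salt and is therefore not expected to expel the ring alkoxide.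

Step 16
Reactants: 8 (1R,5S)-5-{[tert-butyl(dimethyl)silyl]oxy}-1,3,3-trimethyl-2-methylidenecyclohexan-1-ol
Product: 25 (1S,2R,4S)-4-{[tert-butyl(dimethyl)silyl]oxy}-1-(hydroxymethyl)-2,6,6-trimethylcyclohexane-1,2-diol
Conditions: OsO4 (5 mol%), 4-methylmorpholine N-oxide (2 equiv), acetone/H2O, rt → 40 °C
Reagents that add atoms: 4-methylmorpholine N-oxide, C[N+]1([O-])CCOCC1; water, O (both oxygen atoms reach the alkene through OsO4)
Why: Catalytic osmium tetroxide dihydroxylation (Upjohn conditions) should occur on the methylidene face anti to the allylic tertiary hydroxyl, which is also the face free of the axial ring methyl and the axial hydroxyl, so that the new tertiary hydroxyl is trans to the existing one (substrate control sets C6').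

Step 17
Reactants: 25 (1S,2R,4S)-4-{[tert-butyl(dimethyl)silyl]oxy}-1-(hydroxymethyl)-2,6,6-trimethylcyclohexane-1,2-diol
Product: 26 (1R,2R,4S)-4-{[tert-butyl(dimethyl)silyl]oxy}-1,2-dihydroxy-2,6,6-trimethylcyclohexane-1-carbaldehyde
Conditions: SO3·pyridine, DMSO, Et3N, CH2Cl2, 0 °C
Reagents that add atoms: none
Why: Parikh–Doering oxidation converts the only oxidisable (primary) hydroxyl into the aldehyde, which has no α-hydrogen and so cannot epimerise.

Step 18
Reactants: 26 (1R,2R,4S)-4-{[tert-butyl(dimethyl)silyl]oxy}-1,2-dihydroxy-2,6,6-trimethylcyclohexane-1-carbaldehyde; 27 ethyl (2E)-4-(diethoxyphosphoryl)-3-methylbut-2-enoate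
Product: 29 ethyl (2E,4E)-5-[(1R,2R,4S)-4-{[tert-butyl(dimethyl)silyl]oxy}-1,2-dihydroxy-2,6,6-trimethylcyclohexyl]-3-methylpenta-2,4-dienoate, via lithiated phosphonate 28 (not isolated)
Conditions: 27 (3.5 equiv), LiN(SiMe3)2 (3.3 equiv), THF, −78 °C; then 26, −78 → 0 °C
Reagents that add atoms: none
Why: Horner–Wadsworth–Emmons olefination with the vinylogous phosphonate anion should form C7'=C8' E-selectively and bring in C9'–C11' with the E trisubstituted alkene already in place; the excess anion covers the two free tertiary hydroxyls.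

Step 19
Reactants: 29 ethyl (2E,4E)-5-[(1R,2R,4S)-4-{[tert-butyl(dimethyl)silyl]oxy}-1,2-dihydroxy-2,6,6-trimethylcyclohexyl]-3-methylpenta-2,4-dienoate
Product: 30 (1R,2R,4S)-4-{[tert-butyl(dimethyl)silyl]oxy}-1-[(1E,3E)-5-hydroxy-3-methylpenta-1,3-dien-1-yl]-2,6,6-trimethylcyclohexane-1,2-diol
Conditions: iBu2AlH (5 equiv), CH2Cl2, −78 °C; aqueous potassium sodium tartrate
Reagents that add atoms: none
Why: Low-temperature 1,2-reduction of the dienoate by the aluminium hydride gives the allylic alcohol without touching the diene.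

Step 20
Reactants: 30 (1R,2R,4S)-4-{[tert-butyl(dimethyl)silyl]oxy}-1-[(1E,3E)-5-hydroxy-3-methylpenta-1,3-dien-1-yl]-2,6,6-trimethylcyclohexane-1,2-diol
Product: 32 {(2E,4E)-5-[(1R,2R,4S)-4-{[tert-butyl(dimethyl)silyl]oxy}-1,2-dihydroxy-2,6,6-trimethylcyclohexyl]-3-methylpenta-2,4-dien-1-yl}(triphenyl)phosphonium bromide, via allylic bromide 31 (not isolated)
Conditions: NBS, Me2S, CH2Cl2, −20 → 0 °C; then PPh3, rt
Reagents that add atoms: N-bromosuccinimide, O=C1CCC(=O)N1Br; triphenylphosphine, c1ccc(P(c2ccccc2)c2ccccc2)cc1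
Why: Corey–Kim bromination should react only at the primary allylic alcohol (the tertiary alcohols are inert), and triphenylphosphine then gives the salt by SN2 displacement.

Step 21
Reactants: 32 {(2E,4E)-5-[(1R,2R,4S)-4-{[tert-butyl(dimethyl)silyl]oxy}-1,2-dihydroxy-2,6,6-trimethylcyclohexyl]-3-methylpenta-2,4-dien-1-yl}(triphenyl)phosphonium bromide; 24 (2E,4E,6E,8E,10E)-11-[(2S,6S,7aR)-6-{[tert-butyl(dimethyl)silyl]oxy}-4,4,7a-trimethyl-2,4,5,6,7,7a-hexahydro-1-benzofuran-2-yl]-2,7-dimethyldodeca-2,4,6,8,10-pentaenal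
Product: 34 (all-E)-3,3'-bis-O-[tert-butyl(dimethyl)silyl] ether of the target, via phosphorus ylide 33 (not isolated)
Conditions: NaOMe (1.2 equiv), CH2Cl2/MeOH, 0 °C → rt; then EtOAc, 70 °C (Z → E at C11'=C12'), Ar, dark
Reagents that add atoms: none
Why: Wittig olefination joins the two halves at C11'=C12' in methanolic methoxide, which tolerates the free tertiary hydroxyls, and the hindered Z isomer at the new bond is equilibrated thermally to the all-E polyene.

Step 22
Reactants: 34 (all-E)-3,3'-bis-O-[tert-butyl(dimethyl)silyl] ether of the target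
Product: 35 (3S,5R,8S,3'S,5'R,6'R)-5,8-epoxy-5,8,5',6'-tetrahydro-β,β-carotene-3,3',5',6'-tetrol
Conditions: Bu4NF, THF, 0 °C → rt, Ar, dark
Reagents that add atoms: none
Why: Fluoride cleaves both secondary silyl ethers under non-acidic conditions, which matters because acid would epimerise C8 of the dihydrofuran.

Compound list
1 | (4R,6R)-4-hydroxy-2,2,6-trimethylcyclohexan-1-one | O=C1C(C)(C)C[C@H](O)C[C@H]1C | starting material
2 | (4R,6R)-4-{[tert-butyl(dimethyl)silyl]oxy}-2,2,6-trimethylcyclohexan-1-one | O=C1C(C)(C)C[C@H](O[Si](C)(C)C(C)(C)C)C[C@H]1C | intermediate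
3 | N'-[(1E,4R,6R)-4-{[tert-butyl(dimethyl)silyl]oxy}-2,2,6-trimethylcyclohexylidene]-2,4,6-tri(propan-2-yl)benzenesulfonohydrazide | CC(C)c1cc(C(C)C)c(S(=O)(=O)N/N=C2/C(C)(C)C[C@H](O[Si](C)(C)C(C)(C)C)C[C@H]2C)c(C(C)C)c1 | intermediate
4 | [(4R)-4-{[tert-butyl(dimethyl)silyl]oxy}-2,6,6-trimethylcyclohex-1-en-1-yl]lithium | CC1=C([Li])C(C)(C)C[C@H](O[Si](C)(C)C(C)(C)C)C1 | intermediate
5 | [(4R)-4-{[tert-butyl(dimethyl)silyl]oxy}-2,6,6-trimethylcyclohex-1-en-1-yl]methanol | CC1=C(CO)C(C)(C)C[C@H](O[Si](C)(C)C(C)(C)C)C1 | intermediate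
6 | [(1R,4S,6R)-4-{[tert-butyl(dimethyl)silyl]oxy}-2,2,6-trimethyl-7-oxabicyclo[4.1.0]heptan-1-yl]methanol | OC[C@]12C(C)(C)C[C@H](O[Si](C)(C)C(C)(C)C)C[C@@]1(C)O2 | intermediate
7 | tert-butyl{[(1R,3S,6S)-6-(iodomethyl)-1,5,5-trimethyl-7-oxabicyclo[4.1.0]heptan-3-yl]oxy}dimethylsilane | IC[C@]12C(C)(C)C[C@H](O[Si](C)(C)C(C)(C)C)C[C@@]1(C)O2 | intermediate
8 | (1R,5S)-5-{[tert-butyl(dimethyl)silyl]oxy}-1,3,3-trimethyl-2-methylidenecyclohexan-1-ol | C=C1C(C)(C)C[C@H](O[Si](C)(C)C(C)(C)C)C[C@@]1(C)O | intermediate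
9 | (2E)-3-methylpent-2-en-4-yn-1-ol | C#C/C(C)=C/CO | starting material
10 | triethyl{[(2E)-3-methylpent-2-en-4-yn-1-yl]oxy}silane | C#C/C(C)=C/CO[Si](CC)(CC)CC | intermediate
11 | {(3E)-3-methyl-5-[(triethylsilyl)oxy]pent-3-en-1-yn-1-yl}lithium | [Li]C#C/C(C)=C/CO[Si](CC)(CC)CC | intermediate
12 | (4E)-4-methyl-6-[(triethylsilyl)oxy]hex-4-en-2-yn-1-ol | OCC#C/C(C)=C/CO[Si](CC)(CC)CC | intermediate
13 | (2E,4E)-4-methyl-6-[(triethylsilyl)oxy]hexa-2,4-dien-1-ol | OC/C=C/C(C)=C/CO[Si](CC)(CC)CC | intermediate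
14 | methyl (2E,4E)-4-methyl-6-[(triethylsilyl)oxy]hexa-2,4-dien-1-yl carbonate | COC(=O)OC/C=C/C(C)=C/CO[Si](CC)(CC)CC | intermediate
15 | lithium (1R,5S)-5-{[tert-butyl(dimethyl)silyl]oxy}-1,3,3-trimethyl-2-methylidenecyclohexan-1-olate | C=C1C(C)(C)C[C@H](O[Si](C)(C)C(C)(C)C)C[C@@]1(C)O[Li] | intermediate
16 | copper (1R,5S)-5-{[tert-butyl(dimethyl)silyl]oxy}-1,3,3-trimethyl-2-methylidenecyclohexan-1-olate (monovalent copper) | C=C1C(C)(C)C[C@H](O[Si](C)(C)C(C)(C)C)C[C@@]1(C)O[Cu] | intermediate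
17 | tert-butyl(dimethyl){[(1S,3R)-3,5,5-trimethyl-4-methylidene-3-({(3S,4E)-4-methyl-6-[(triethylsilyl)oxy]hexa-1,4-dien-3-yl}oxy)cyclohexyl]oxy}silane | C=C1C(C)(C)C[C@H](O[Si](C)(C)C(C)(C)C)C[C@@]1(C)O[C@@H](C=C)/C(C)=C/CO[Si](CC)(CC)CC | intermediate
18 | tert-butyl(dimethyl){[(2S,6S,7aR)-4,4,7a-trimethyl-2-{(2E)-4-[(triethylsilyl)oxy]but-2-en-2-yl}-2,4,5,6,7,7a-hexahydro-1-benzofuran-6-yl]oxy}silane | CC[Si](CC)(CC)OC/C=C(\C)[C@@H]1C=C2C(C)(C)C[C@H](O[Si](C)(C)C(C)(C)C)C[C@@]2(C)O1 | intermediate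
19 | (2E)-3-[(2S,6S,7aR)-6-{[tert-butyl(dimethyl)silyl]oxy}-4,4,7a-trimethyl-2,4,5,6,7,7a-hexahydro-1-benzofuran-2-yl]but-2-en-1-ol | OC/C=C(\C)[C@@H]1C=C2C(C)(C)C[C@H](O[Si](C)(C)C(C)(C)C)C[C@@]2(C)O1 | intermediate
20 | {[(2S,6S,7aR)-2-[(2E)-4-bromobut-2-en-2-yl]-4,4,7a-trimethyl-2,4,5,6,7,7a-hexahydro-1-benzofuran-6-yl]oxy}(tert-butyl)dimethylsilane | BrC/C=C(\C)[C@@H]1C=C2C(C)(C)C[C@H](O[Si](C)(C)C(C)(C)C)C[C@@]2(C)O1 | intermediate
21 | {(2E)-3-[(2S,6S,7aR)-6-{[tert-butyl(dimethyl)silyl]oxy}-4,4,7a-trimethyl-2,4,5,6,7,7a-hexahydro-1-benzofuran-2-yl]but-2-en-1-yl}(triphenyl)phosphonium bromide | [Br-].C(/C=C(\C)[C@@H]1C=C2C(C)(C)C[C@H](O[Si](C)(C)C(C)(C)C)C[C@@]2(C)O1)[P+](c1ccccc1)(c1ccccc1)c1ccccc1 | intermediate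
22 | (2E,4E,6E)-2,7-dimethylocta-2,4,6-trienedial | O=C/C(C)=C/C=C/C=C(C)/C=O | starting material
23 | phosphorus ylide of 21 (carbanion at C11 next to the triphenylphosphonium group) | [CH-](/C=C(\C)[C@@H]1C=C2C(C)(C)C[C@H](O[Si](C)(C)C(C)(C)C)C[C@@]2(C)O1)[P+](c1ccccc1)(c1ccccc1)c1ccccc1 | intermediate
24 | (2E,4E,6E,8E,10E)-11-[(2S,6S,7aR)-6-{[tert-butyl(dimethyl)silyl]oxy}-4,4,7a-trimethyl-2,4,5,6,7,7a-hexahydro-1-benzofuran-2-yl]-2,7-dimethyldodeca-2,4,6,8,10-pentaenal | CC(/C=O)=C\C=C\C=C(C)\C=C\C=C(/C)[C@@H]1C=C2C(C)(C)C[C@H](O[Si](C)(C)C(C)(C)C)C[C@@]2(C)O1 | intermediate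
25 | (1S,2R,4S)-4-{[tert-butyl(dimethyl)silyl]oxy}-1-(hydroxymethyl)-2,6,6-trimethylcyclohexane-1,2-diol | OC[C@@]1(O)C(C)(C)C[C@H](O[Si](C)(C)C(C)(C)C)C[C@@]1(C)O | intermediate
26 | (1R,2R,4S)-4-{[tert-butyl(dimethyl)silyl]oxy}-1,2-dihydroxy-2,6,6-trimethylcyclohexane-1-carbaldehyde | O=C[C@@]1(O)C(C)(C)C[C@H](O[Si](C)(C)C(C)(C)C)C[C@@]1(C)O | intermediate
27 | ethyl (2E)-4-(diethoxyphosphoryl)-3-methylbut-2-enoate | CCOC(=O)/C=C(\C)CP(=O)(OCC)OCC | starting material
28 | lithium salt of 27 (carbanion at C4) | [Li+].CCOC(=O)/C=C(\C)[CH-]P(=O)(OCC)OCC | intermediate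
29 | ethyl (2E,4E)-5-[(1R,2R,4S)-4-{[tert-butyl(dimethyl)silyl]oxy}-1,2-dihydroxy-2,6,6-trimethylcyclohexyl]-3-methylpenta-2,4-dienoate | CCOC(=O)/C=C(C)/C=C/[C@@]1(O)C(C)(C)C[C@H](O[Si](C)(C)C(C)(C)C)C[C@@]1(C)O | intermediate
30 | (1R,2R,4S)-4-{[tert-butyl(dimethyl)silyl]oxy}-1-[(1E,3E)-5-hydroxy-3-methylpenta-1,3-dien-1-yl]-2,6,6-trimethylcyclohexane-1,2-diol | OC/C=C(C)/C=C/[C@@]1(O)C(C)(C)C[C@H](O[Si](C)(C)C(C)(C)C)C[C@@]1(C)O | intermediate
31 | (1R,2R,4S)-1-[(1E,3E)-5-bromo-3-methylpenta-1,3-dien-1-yl]-4-{[tert-butyl(dimethyl)silyl]oxy}-2,6,6-trimethylcyclohexane-1,2-diol | BrC/C=C(C)/C=C/[C@@]1(O)C(C)(C)C[C@H](O[Si](C)(C)C(C)(C)C)C[C@@]1(C)O | intermediate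
32 | {(2E,4E)-5-[(1R,2R,4S)-4-{[tert-butyl(dimethyl)silyl]oxy}-1,2-dihydroxy-2,6,6-trimethylcyclohexyl]-3-methylpenta-2,4-dien-1-yl}(triphenyl)phosphonium bromide | [Br-].C(/C=C(C)/C=C/[C@@]1(O)C(C)(C)C[C@H](O[Si](C)(C)C(C)(C)C)C[C@@]1(C)O)[P+](c1ccccc1)(c1ccccc1)c1ccccc1 | intermediate
33 | phosphorus ylide of 32 (carbanion at C11' next to the triphenylphosphonium group) | [CH-](/C=C(C)/C=C/[C@@]1(O)C(C)(C)C[C@H](O[Si](C)(C)C(C)(C)C)C[C@@]1(C)O)[P+](c1ccccc1)(c1ccccc1)c1ccccc1 | intermediate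
34 | (all-E)-3,3'-bis-O-[tert-butyl(dimethyl)silyl] ether of 35 | CC(/C=C/C=C(C)/C=C/[C@@]1(O)C(C)(C)C[C@H](O[Si](C)(C)C(C)(C)C)C[C@@]1(C)O)=C\C=C\C=C(C)\C=C\C=C(/C)[C@@H]1C=C2C(C)(C)C[C@H](O[Si](C)(C)C(C)(C)C)C[C@@]2(C)O1 | intermediate
35 | (3S,5R,8S,3'S,5'R,6'R)-5,8-epoxy-5,8,5',6'-tetrahydro-β,β-carotene-3,3',5',6'-tetrol (all-E) | CC(/C=C/C=C(C)/C=C/[C@@]1(O)C(C)(C)C[C@H](O)C[C@@]1(C)O)=C\C=C\C=C(C)\C=C\C=C(/C)[C@@H]1C=C2C(C)(C)C[C@H](O)C[C@@]2(C)O1 | target

Total step count: 22.
Longest linear sequence: 13 steps (steps 1–6, 11–15, 21, 22; the triol branch, steps 1–6, 16–20, 21, 22, is equally long).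

Steps most likely to fail

Step 11. The bulky tertiary copper alkoxide may react too slowly with the allyl-iridium intermediate, attack the distal diene terminus, or erode catalyst control of C8. The fallback avoids the intermolecular etherification altogether; it sets out from 8 and comes back at 18. Ozonolysis of 8 (O3, CH2Cl2/MeOH, −78 °C; Me2S) should give the α-hydroxy ketone F1. Heating F1 with (triphenylphosphoranylidene)ketene, Ph3P=C=C=O, in toluene should give the butenolide F2 by O-acylation and intramolecular Wittig reaction, which closes the same C6=C7 bond. In parallel, but-2-yn-1-ol is hydrozirconated (Cp2Zr(H)Cl) and iodinated to (2E)-3-iodobut-2-en-1-ol F3, which is silylated (Et3SiCl, imidazole) to the vinyl iodide F4. Iodine–lithium exchange on F4 (t-BuLi, Et2O, −78 °C) and addition to F2 should give the lactol F5. Ionic reduction (Et3SiH, BF3·OEt2, CH2Cl2, −78 °C) is expected to deliver 18 together with its C8 epimer, to be separated by chromatography. This route gives up catalyst control of C8.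

Step 12. The C7 ruthenium alkylidene may fail to add to the doubly neopentyl methylidene, so that dimerisation through the vinyl group or ruthenium-hydride double-bond migration takes over. The fallback replaces alkene–alkene metathesis by a carbonyl olefination at C6; it sets out from 8 and comes back at 18. Ozonolysis of 8 gives the α-hydroxy ketone F1 as above. Its copper alkoxide is etherified with 14 under the conditions of step 11 to give the keto ether F6. Treatment with one equivalent of Mo(=CHCMe2Ph)(=N-2,6-iPr2C6H3)[OCMe(CF3)2]2 (benzene, rt) should convert the vinyl group into a C7 molybdenum alkylidene, which olefinates the C6 ketone intramolecularly in a Wittig-like step driven by the Mo=O bond and gives 18.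

Step 16. Osmylation may be slow at the hindered methylidene or show poor facial selectivity. The fallback builds the trans-diol by epoxide opening; it sets out from 5 and comes back at 25. Sharpless epoxidation of 5 with L-(+)-diethyl tartrate (Ti(OiPr)4, t-BuOOH, CH2Cl2, −20 °C) should give the syn epoxy alcohol F7. Acid-catalysed hydrolysis (cat. HClO4, THF/H2O, 0 °C) is expected to open F7 at the methyl-bearing carbon with inversion (trans-diaxial opening at the less hindered epoxide carbon) to give 25.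

Further compounds
F1 | step 11 | (2R,4S)-4-{[tert-butyl(dimethyl)silyl]oxy}-2-hydroxy-2,6,6-trimethylcyclohexan-1-one | O=C1C(C)(C)C[C@H](O[Si](C)(C)C(C)(C)C)C[C@@]1(C)O
F2 | step 11 | (6S,7aR)-6-{[tert-butyl(dimethyl)silyl]oxy}-4,4,7a-trimethyl-5,6,7,7a-tetrahydro-1-benzofuran-2(4H)-one | O=C1C=C2C(C)(C)C[C@H](O[Si](C)(C)C(C)(C)C)C[C@@]2(C)O1
F3 | step 11 | (2E)-3-iodobut-2-en-1-ol | OC/C=C(\C)I
F4 | step 11 | triethyl{[(2E)-3-iodobut-2-en-1-yl]oxy}silane | CC[Si](CC)(CC)OC/C=C(\C)I
F5 | step 11 | (6S,7aR)-6-{[tert-butyl(dimethyl)silyl]oxy}-4,4,7a-trimethyl-2-{(2E)-4-[(triethylsilyl)oxy]but-2-en-2-yl}-2,4,5,6,7,7a-hexahydro-1-benzofuran-2-ol (mixture at C2) | CC[Si](CC)(CC)OC/C=C(\C)C1(O)C=C2C(C)(C)C[C@H](O[Si](C)(C)C(C)(C)C)C[C@@]2(C)O1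
F6 | step 12 | (2R,4S)-4-{[tert-butyl(dimethyl)silyl]oxy}-2,6,6-trimethyl-2-({(3S,4E)-4-methyl-6-[(triethylsilyl)oxy]hexa-1,4-dien-3-yl}oxy)cyclohexan-1-one | O=C1C(C)(C)C[C@H](O[Si](C)(C)C(C)(C)C)C[C@@]1(C)O[C@@H](C=C)/C(C)=C/CO[Si](CC)(CC)CC
F7 | step 16 | [(1S,4S,6S)-4-{[tert-butyl(dimethyl)silyl]oxy}-2,2,6-trimethyl-7-oxabicyclo[4.1.0]heptan-1-yl]methanol (epoxide oxygen cis to the silyloxy group) | OC[C@@]12C(C)(C)C[C@H](O[Si](C)(C)C(C)(C)C)C[C@]1(C)O2
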